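## Retrosynthetic overview

1. All 20 skeletal carbons and the E-allylic acetate come from (2E,6E,10E)-geranylgeraniol 1, used as its acetate 2; no C–C bond is made outside one cyclisation.
2. Retro: the two ketone carbons (C8 and C9, labdane numbering) are the ends of a cleaved tetrasubstituted alkene, so the 1,6-diketone goes back to the decalin diene 3 (ent-labda-8,13E-dien-15-yl acetate).
3. Retro: 3 is opened at C4–C5 and C9–C10 to 2, i.e. one catalyst-controlled, proton-initiated polyene cyclisation that sets C5 and C10 (5R,10R) and ends by loss of H-9.
4. Ring order (forward): ring A, then ring B in the same cascade (2 → 3); ring B is then opened again through ozonide 4 to the seco-diketone target 5.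

Assumption: the target is read as the 8,9-seco-ent-labdane with (5R,10R) configuration (C5 carries the 3-oxobutyl chain, C10 the methyl and the acyl group), and all-E geranylgeraniol (annatto-derived, sold in bulk) is taken as the commercial starting material.

## Route

Step 1
Reactants: 1 (2E,6E,10E)-geranylgeraniol
Product: 2 (2E,6E,10E)-geranylgeranyl acetate
Conditions: Ac2O (1.5 equiv), pyridine, 4-(dimethylamino)pyridine (5 mol %), CH2Cl2, 0 °C to rt
Reagents that add atoms: acetic anhydride, CC(=O)OC(C)=O
Why: Nucleophilic acyl substitution (4-(dimethylamino)pyridine-catalysed acetylation) of the primary allylic alcohol under basic, non-ionising conditions leaves the three E-alkenes untouched and forms no stereocentre.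

Step 2
Reactants: 2 (2E,6E,10E)-geranylgeranyl acetate
Product: 3 ent-labda-8,13E-dien-15-yl acetate, i.e. (2E)-3-methyl-5-[(4aR,8aR)-2,5,5,8a-tetramethyl-3,4,4a,5,6,7,8,8a-octahydronaphthalen-1-yl]pent-2-en-1-yl acetate
Conditions: chiral acid HN[P(=NSO2CF3)(O2-binaphthyl-Ar2)]2 (Ar = spiro[cyclohexane-1,9'-fluoren]-2'-yl at both 3,3'-positions; enantiomer for the 5R,10R series), 5 mol %, (CF3)3COH/CH2Cl2 4:1, 0.05 M, −20 °C, 48 h; Et3N quench; AgNO3–silica chromatography
Reagents that add atoms: none
Why: Proposed new method: the confined, strongly acidic imidodiphosphorimidate protonates the most accessible terminal isopropylidene alkene of 2 inside its pocket while the fluoroalcohol stabilises the developing charge; the all-E chain reacts through a chair–chair fold by two anti additions (C4–C5, then C9–C10), which fixes H-5 and CH3-10 trans, and the pocket selects the face, so the mirror image of the catalyst enantiomer that gives natural (−)-ambrox (5S,10S series) from (3E,7E)-homofarnesol should give 5R,10R; the charge arriving at C8 is quenched by the counter-anion removing the axial, hyperconjugatively aligned H-9 to give the tetrasubstituted (most stable) 8(9)-alkene, and the 13-alkene is expected to stay out because its hydrogen-bonded allylic acetate lowers its nucleophilicity and the run is cold and quenched at full conversion; the closest known reaction types are the imidodiphosphorimidate-catalysed asymmetric proton-initiated cyclisation of homofarnesol to ambrox in fluorinated alcohol (oxygen-terminated) and catalytic asymmetric cationic rearrangements of pure hydrocarbons that end by counter-anion deprotonation to an alkene.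

Step 3
Reactants: 3 ent-labda-8,13E-dien-15-yl acetate
Product: 5 (2E)-3-methyl-6-oxo-6-[(1R,2R)-1,3,3-trimethyl-2-(3-oxobutyl)cyclohexyl]hex-2-en-1-yl acetate, via ozonide 4 (not isolated)
Conditions: O3, CH2Cl2, Sudan red 7B (end-point dye), −78 °C; then PPh3 (1.2 equiv), −78 °C to rt; neutral work-up
Reagents that add atoms: ozone, [O-][O+]=O
Why: Ozonolysis (Criegee mechanism) with reductive work-up: ozone attacks the tetrasubstituted, most electron-rich C8=C9 alkene faster than the C13=C14 alkene, which is deactivated by its allylic acetate; the dye end-point stops the gas before the second alkene reacts, PPh3 reduces the ozonide to the two ketones, and C5 and C10 cannot epimerise (C10 is quaternary, C5 is not alpha to either carbonyl).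

## Compound list

1 | (2E,6E,10E)-geranylgeraniol | CC(C)=CCC/C(C)=C/CC/C(C)=C/CC/C(C)=C/CO | starting material
2 | (2E,6E,10E)-geranylgeranyl acetate | CC(C)=CCC/C(C)=C/CC/C(C)=C/CC/C(C)=C/COC(C)=O | intermediate
3 | ent-labda-8,13E-dien-15-yl acetate, (5R,10R), trans-fused | CC1=C(CC/C(C)=C/COC(C)=O)[C@]2(C)CCCC(C)(C)[C@H]2CC1 | intermediate
4 | 8,9-ozonide of 3 (1,2,4-trioxolane spanning C8 and C9; configuration at these two carbons not specified) | CC12CC[C@@H]3C(C)(C)CCC[C@@]3(C)C(CC/C(C)=C/COC(C)=O)(OO1)O2 | intermediate
5 | (2E)-3-methyl-6-oxo-6-[(1R,2R)-1,3,3-trimethyl-2-(3-oxobutyl)cyclohexyl]hex-2-en-1-yl acetate (15-acetoxy-8,9-seco-ent-labd-13E-ene-8,9-dione) | CC(=O)CC[C@@H]1C(C)(C)CCC[C@@]1(C)C(=O)CC/C(C)=C/COC(C)=O | target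

## Step count and risks

Total steps: 3. Longest linear sequence: 3.

Most likely to fail, in order:

1. Step 2. This step has no direct precedent and carries four risks:
   - The C8 cation may be captured by the 13-alkene to give a tricycle; this is known to happen readily with strong acids on this chain.
   - The allylic acetate may ionise in the acidic fluoroalcohol.
   - Proton loss may give regio-isomeric alkenes in place of the 8(9)-alkene.
   - The sense and level of induction are assumed by analogy and must be checked (sign of rotation of 5, or CD of 3).

   Fallback, setting out from 1 and coming back at 3: phosphorylate 1 with CCl3CN and bis(triethylammonium) hydrogen phosphate in MeCN to geranylgeranyl diphosphate F1 (ammonium salt after ion exchange). Cyclise it with recombinant ent-copalyl diphosphate synthase (0.1 mM MgCl2, pH 7.5 NH4HCO3 buffer, 30 °C) to ent-copalyl diphosphate F2; the enzyme stops at the bicycle and fixes the ent configuration. Hydrolyse with alkaline phosphatase to ent-copalol F3 and acetylate (Ac2O, pyridine) to ent-copalyl acetate F4. Then move the exocyclic 8(17)-alkene into the tetrasubstituted position with I2 (5 mol %) in benzene at 60 °C, which gives 3. The last isomerisation is itself the weak point of this fallback, because of the acid-sensitive allylic acetate.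

2. Step 3. Ozone may also cleave the 13-alkene, or the hindered tetrasubstituted alkene may give epoxide instead of cleavage; the 1,6-diketone can also undergo aldol closure if the work-up is not neutral.

   Fallback, setting out from 3 and coming back at 5: epoxidise 3 with mCPBA (1.05 equiv, NaHCO3, CH2Cl2, −20 °C), which selects the tetrasubstituted alkene, to the 8,9-epoxide F5. Then treat with H5IO6 in wet THF (0 °C to rt), which opens the epoxide to the 8,9-diol F6 (not isolated) and cleaves the glycol to 5.

3. Step 1. The risk is low: traces of acid could isomerise or ionise the allylic system, and Z-isomers in commercial 1 would carry through.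

   Fallback, setting out from 1 and coming back at 2: neutral biocatalytic transesterification with vinyl acetate and immobilised Candida antarctica lipase B in hexane at 30 °C; it forms no new compound (F0).

## Further compounds

F1 | step 2 | (2E,6E,10E)-geranylgeranyl diphosphate | CC(C)=CCC/C(C)=C/CC/C(C)=C/CC/C(C)=C/COP(=O)(O)OP(=O)(O)O
F2 | step 2 | ent-copalyl diphosphate (ent-labda-8(17),13E-dien-15-yl diphosphate) | C[C@@]12CCCC(C)(C)[C@H]1CCC(=C)[C@H]2CC/C(C)=C/COP(=O)(O)OP(=O)(O)O
F3 | step 2 | ent-copalol (ent-labda-8(17),13E-dien-15-ol) | C[C@@]12CCCC(C)(C)[C@H]1CCC(=C)[C@H]2CC/C(C)=C/CO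
F4 | step 2 | ent-copalyl acetate | C[C@@]12CCCC(C)(C)[C@H]1CCC(=C)[C@H]2CC/C(C)=C/COC(C)=O
F5 | step 3 | 8,9-epoxide of 3 (epoxide carbons not specified) | CC12CC[C@@H]3C(C)(C)CCC[C@@]3(C)C1(CC/C(C)=C/COC(C)=O)O2
F6 | step 3 | 8,9-diol from F5 (carbinol carbons not specified) | CC1(O)CC[C@@H]2C(C)(C)CCC[C@@]2(C)C1(O)CC/C(C)=C/COC(C)=O
F0 | step 1 | none | none
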